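The triol ring is cut at the C1–C6 bond (carotenoid numbering: C1 gem-dimethyl carbon, C3 secondary carbinol, C5 methyl carbinol, C6 side-chain carbinol). The feature used is that C6 of the trihydroxycyclohexane ring lies between C1 and C5, so a tertiary C1 radical can attack a C6 ketone. In one operation, iron-hydride hydrogen-atom transfer to an isobutenyl group closes the cyclohexane, forms the C1–C6 bond and sets C6 from the C3 and C5 centres. The precursor is an acyclic (3R,5R)-bis(triethylsilyloxy) benzyloxymethyl ketone made by catalytic asymmetric aldol and reduction; the ring is later joined as a vinylstannane to an actinol-derived bromo-ylidenebutenolide polyene.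

Key step: step 10

Assumption: in the oxazaborolidine reduction (step 4) the isobutenyl group is taken as the larger ketone substituent, which fixes the (S)-catalyst (the antipode would be used if the sense proved reversed); LDA, LiHMDS, n-BuLi and DIBAL-H are used as commercial solutions.

Step 1
Reactants: 1 mesityl oxide
Product: 3 4-methyl-2-(trimethylsilyloxy)penta-1,3-diene, via lithium dienolate 2 (not isolated)
Conditions: LDA, THF, −78 °C; TMSCl, −78 °C → rt
Reagents that add atoms: chlorotrimethylsilane, C[Si](C)(C)Cl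
Why: Kinetic deprotonation of the α′-methyl group and O-silylation (kinetic enolate trapping) should give the 2-silyloxydiene, whose terminal CH2 is the only nucleophilic carbon in the next step.

Step 2
Reactants: 3 4-methyl-2-(trimethylsilyloxy)penta-1,3-diene; 4 methyl pyruvate
Product: 6 methyl (2R)-2-hydroxy-2,6-dimethyl-4-oxohept-5-enoate, via trimethylsilyl ether 5 (not isolated)
Conditions: Cu(OTf)2/(R,R)-t-Bu-box (10 mol %), THF, −78 °C; then 1 M HCl, THF, 0 °C
Reagents that add atoms: none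
Why: Copper(II)–bis(oxazoline)-catalysed Mukaiyama aldol, in which the pyruvate is held as a five-membered chelate on square-planar copper and the enol silane adds to the ketone face left open by the tert-butyl groups, which for the (R,R) ligand is the Re face and should give the (R)-carbinol (mirror image of the established (S,S)→(S) sense); the silyl group transferred to oxygen is then hydrolysed.

Step 3
Reactants: 6 methyl (2R)-2-hydroxy-2,6-dimethyl-4-oxohept-5-enoate
Product: 7 methyl (2R)-2,6-dimethyl-4-oxo-2-(triethylsilyloxy)hept-5-enoate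
Conditions: TESOTf, 2,6-lutidine, CH2Cl2, −78 → 0 °C
Reagents that add atoms: triethylsilyl triflate, CC[Si](CC)(CC)OS(=O)(=O)C(F)(F)F
Why: Silyl triflate silylation is the standard way to cap a hindered tertiary α-hydroxy ester, and the bulky ether keeps the oxygen from binding borane in step 4 and from chelating iron in step 10.

Step 4
Reactants: 7 methyl (2R)-2,6-dimethyl-4-oxo-2-(triethylsilyloxy)hept-5-enoate
Product: 8 methyl (2R,4R)-4-hydroxy-2,6-dimethyl-2-(triethylsilyloxy)hept-5-enoate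
Conditions: (S)-Me-CBS oxazaborolidine (0.2 equiv), catecholborane, toluene, −78 °C
Reagents that add atoms: none
Why: Corey–Bakshi–Shibata reduction, in which the (S)-catalyst with the isobutenyl group as the large substituent should deliver hydride to give the (4R)-allylic alcohol under catalyst control, while catecholborane at −78 °C spares the ester and the alkene.

Step 5
Reactants: 8 methyl (2R,4R)-4-hydroxy-2,6-dimethyl-2-(triethylsilyloxy)hept-5-enoate
Product: 9 methyl (2R,4R)-2,6-dimethyl-2,4-bis(triethylsilyloxy)hept-5-enoate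
Conditions: TESCl, imidazole, DMF, 0 °C
Reagents that add atoms: chlorotriethylsilane, CC[Si](Cl)(CC)CC
Why: Imidazole-promoted silylation of the secondary allylic alcohol is fast and removes the γ-hydroxy ester before it can lactonise.

Step 6
Reactants: 9 methyl (2R,4R)-2,6-dimethyl-2,4-bis(triethylsilyloxy)hept-5-enoate
Product: 10 (2R,4R)-2,6-dimethyl-2,4-bis(triethylsilyloxy)hept-5-enal
Conditions: DIBAL-H, CH2Cl2, −78 °C; Rochelle salt
Reagents that add atoms: none
Why: DIBAL reduction of an α-silyloxy ester at −78 °C should stop at the aldehyde because the chelated aluminium hemiacetal survives until work-up, and the quaternary α-carbon cannot epimerise.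

Step 7
Reactants: 11 benzyl chloromethyl ether
Product: 12 [(benzyloxy)methyl]tributylstannane
Conditions: Bu3SnH, LDA, THF, 0 °C; then 11, −78 °C → rt
Reagents that add atoms: tributyltin hydride, CCCC[SnH](CCCC)CCCC
Why: Deprotonated tributyltin hydride displaces chloride from the chloromethyl ether (SN2) to give the α-alkoxymethylstannane that serves as a benzyloxymethyl anion source.

Step 8
Reactants: 10 (2R,4R)-2,6-dimethyl-2,4-bis(triethylsilyloxy)hept-5-enal; 12 [(benzyloxy)methyl]tributylstannane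
Product: 14 (3R,5R)-1-(benzyloxy)-3,7-dimethyl-3,5-bis(triethylsilyloxy)oct-6-en-2-ol (both C2 epimers), via benzyloxymethyllithium 13 (not isolated)
Conditions: 12, n-BuLi, THF, −78 °C; then 10, −78 °C; NH4Cl quench at −78 °C
Reagents that add atoms: none
Why: Tin–lithium exchange followed by 1,2-addition to the non-enolisable aldehyde should give the carbinol, whose configuration is irrelevant because it is oxidised next, and the cold quench prevents 1,2-silyl migration to the new alkoxide.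

Step 9
Reactants: 14 (3R,5R)-1-(benzyloxy)-3,7-dimethyl-3,5-bis(triethylsilyloxy)oct-6-en-2-ol
Product: 15 (3R,5R)-1-(benzyloxy)-3,7-dimethyl-3,5-bis(triethylsilyloxy)oct-6-en-2-one
Conditions: Dess–Martin periodinane, pyridine, CH2Cl2, 0 °C → rt
Reagents that add atoms: none
Why: Dess–Martin oxidation converts the hindered secondary alcohol into the ketone under buffered conditions that leave the silyl ethers, the benzyl ether and the alkene untouched.

Step 10
Reactants: 15 (3R,5R)-1-(benzyloxy)-3,7-dimethyl-3,5-bis(triethylsilyloxy)oct-6-en-2-one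
Product: 16 (1S,4S,6R)-1-[(benzyloxy)methyl]-2,2,6-trimethyl-4,6-bis(triethylsilyloxy)cyclohexan-1-ol
Conditions: Fe(acac)3 (30 mol %), PhSiH3 (2.5 equiv), EtOH/ethylene glycol 5:1, 60 °C, degassed
Reagents that add atoms: none
Why: An iron hydride formed from Fe(acac)3 and phenylsilane transfers a hydrogen atom to the alkene CH (C2), leaving the nucleophilic tertiary radical at C1 that attacks the inductively activated ketone carbon C6; the resulting alkoxy radical should be reduced by iron(II) and protonated by ethanol faster than it can fragment. The closest known reaction type is the iron-mediated hydrogen-atom-transfer cyclisation of alkene-tethered ketones to tertiary cycloalkanols. The cyclohexane ring closes in the 6-exo-trig mode through the new C1–C6 bond. The C6 stereocentre is controlled by the C3 and C5 centres already present: in the favoured chair the C3 silyloxy group and the C5 methyl group are equatorial, the C5 silyloxy group is axial, and the carbonyl oxygen takes the axial site anti to the C5–O dipole while the bulkier benzyloxymethyl arm stays equatorial. The step needs the C6 hydroxyl trans to the C5 oxygen, and this is secured by the two bulky, non-chelating triethylsilyl ethers, which keep iron from bridging the ketone and C5 oxygens, and by the equatorial preference of the CH2OBn group. Silyl ethers and the benzyl ether are inert to the neutral conditions, and the quaternary C5 centre cannot epimerise.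

Step 11
Reactants: 16 (1S,4S,6R)-1-[(benzyloxy)methyl]-2,2,6-trimethyl-4,6-bis(triethylsilyloxy)cyclohexan-1-ol
Product: 17 (1S,4S,6R)-1-(hydroxymethyl)-2,2,6-trimethyl-4,6-bis(triethylsilyloxy)cyclohexan-1-ol
Conditions: H2 (1 atm), 10% Pd/C, EtOAc, rt
Reagents that add atoms: none
Why: Hydrogenolysis of the benzyl ether is clean here because no alkene is present and triethylsilyl ethers survive palladium in ethyl acetate.

Step 12
Reactants: 17 (1S,4S,6R)-1-(hydroxymethyl)-2,2,6-trimethyl-4,6-bis(triethylsilyloxy)cyclohexan-1-ol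
Product: 18 (1R,4S,6R)-1-hydroxy-2,2,6-trimethyl-4,6-bis(triethylsilyloxy)cyclohexane-1-carbaldehyde
Conditions: IBX, DMSO/THF, rt
Reagents that add atoms: none
Why: IBX oxidation takes the primary alcohol of a 1,2-diol to the α-hydroxy aldehyde without glycol cleavage, and the product has no α-hydrogen to epimerise.

Step 13
Reactants: 18 (1R,4S,6R)-1-hydroxy-2,2,6-trimethyl-4,6-bis(triethylsilyloxy)cyclohexane-1-carbaldehyde
Product: 19 (1S,4S,6R)-1-ethynyl-2,2,6-trimethyl-4,6-bis(triethylsilyloxy)cyclohexan-1-ol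
Conditions: dimethyl (1-diazo-2-oxopropyl)phosphonate, K2CO3, MeOH, 0 °C → rt
Reagents that add atoms: dimethyl (1-diazo-2-oxopropyl)phosphonate, COP(=O)(OC)C(=[N+]=[N-])C(C)=O
Why: Seyferth–Gilbert homologation with the Ohira–Bestmann reagent converts the non-enolisable aldehyde into the terminal alkyne under mild carbonate conditions that tolerate the free tertiary alcohol and the silyl ethers.

Step 14
Reactants: 19 (1S,4S,6R)-1-ethynyl-2,2,6-trimethyl-4,6-bis(triethylsilyloxy)cyclohexan-1-ol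
Product: 20 (1R,4S,6R)-1-[(E)-2-(tributylstannyl)ethenyl]-2,2,6-trimethyl-4,6-bis(triethylsilyloxy)cyclohexan-1-ol
Conditions: Bu3SnH, PdCl2(PPh3)2 (3 mol %), THF, 0 °C → rt
Reagents that add atoms: tributyltin hydride, CCCC[SnH](CCCC)CCCC
Why: Palladium-catalysed syn-hydrostannation should place tin on the terminal carbon because the fully substituted carbinol blocks the internal position, which gives the (E)-vinylstannane.

Step 15
Reactants: 21 (4R,6R)-actinol
Product: 22 (4R,6R)-2,2,6-trimethyl-4-(triethylsilyloxy)cyclohexan-1-one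
Conditions: TESCl, imidazole, DMF, 0 °C → rt
Reagents that add atoms: chlorotriethylsilane, CC[Si](Cl)(CC)CC
Why: Imidazole-promoted silylation protects the secondary alcohol for the enolate chemistry and puts the same silyl group on all three ring oxygens for one final deprotection.

Step 16
Reactants: 22 (4R,6R)-2,2,6-trimethyl-4-(triethylsilyloxy)cyclohexan-1-one
Product: 24 (4R)-2,6,6-trimethyl-4-(triethylsilyloxy)cyclohex-1-en-1-yl trifluoromethanesulfonate, via lithium enolate 23 (not isolated)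
Conditions: LDA, THF, −78 → 0 °C; PhNTf2, −78 °C → rt
Reagents that add atoms: N-phenylbis(trifluoromethanesulfonimide), O=S(=O)(N(c1ccccc1)S(=O)(=O)C(F)(F)F)C(F)(F)F
Why: The ketone has a single α-hydrogen, so only one enolate can form and its O-triflation gives the tetrasubstituted enol triflate, the C6 centre being erased on purpose and the C4 centre lying out of reach.

Step 17
Reactants: 24 (4R)-2,6,6-trimethyl-4-(triethylsilyloxy)cyclohex-1-en-1-yl trifluoromethanesulfonate; 25 (2E)-3-methylpent-2-en-4-yn-1-ol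
Product: 26 (2E)-3-methyl-5-[(4R)-2,6,6-trimethyl-4-(triethylsilyloxy)cyclohex-1-en-1-yl]pent-2-en-4-yn-1-ol
Conditions: Pd(PPh3)4 (5 mol %), CuI (10 mol %), i-Pr2NH, DMF, rt
Reagents that add atoms: none
Why: Sonogashira coupling of the alkenyl triflate with the terminal enyne installs the ring double bond and the alkyne without a dehydration step, keeps the (E)-geometry of the enyne and tolerates the free allylic alcohol.

Step 18
Reactants: 26 (2E)-3-methyl-5-[(4R)-2,6,6-trimethyl-4-(triethylsilyloxy)cyclohex-1-en-1-yl]pent-2-en-4-yn-1-ol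
Product: 27 (2E)-3-methyl-5-[(4R)-2,6,6-trimethyl-4-(triethylsilyloxy)cyclohex-1-en-1-yl]pent-2-en-4-ynal
Conditions: MnO2, CH2Cl2, rt
Reagents that add atoms: none
Why: Manganese dioxide oxidises the allylic alcohol selectively to the enynal without double-bond isomerisation.

Step 19
Reactants: 27 (2E)-3-methyl-5-[(4R)-2,6,6-trimethyl-4-(triethylsilyloxy)cyclohex-1-en-1-yl]pent-2-en-4-ynal
Product: 28 ethyl (2E,4E,6E)-7-methyl-9-[(4R)-2,6,6-trimethyl-4-(triethylsilyloxy)cyclohex-1-en-1-yl]nona-2,4,6-trien-8-ynoate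
Conditions: triethyl 4-phosphonocrotonate, LiHMDS, THF, −78 → 0 °C
Reagents that add atoms: triethyl 4-phosphonocrotonate, CCOC(=O)/C=C/CP(=O)(OCC)OCC
Why: Horner–Wadsworth–Emmons olefination with the vinylogous phosphonate adds four carbons and should form the new disubstituted double bond with E geometry.

Step 20
Reactants: 28 ethyl (2E,4E,6E)-7-methyl-9-[(4R)-2,6,6-trimethyl-4-(triethylsilyloxy)cyclohex-1-en-1-yl]nona-2,4,6-trien-8-ynoate
Product: 29 (2E,4E,6E)-7-methyl-9-[(4R)-2,6,6-trimethyl-4-(triethylsilyloxy)cyclohex-1-en-1-yl]nona-2,4,6-trien-8-yn-1-ol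
Conditions: DIBAL-H, CH2Cl2, −78 °C
Reagents that add atoms: none
Why: DIBAL reduces the conjugated ester in the 1,2-sense to the allylic alcohol and leaves the silyl ether and the enyne alone.

Step 21
Reactants: 29 (2E,4E,6E)-7-methyl-9-[(4R)-2,6,6-trimethyl-4-(triethylsilyloxy)cyclohex-1-en-1-yl]nona-2,4,6-trien-8-yn-1-ol
Product: 30 (2E,4E,6E)-7-methyl-9-[(4R)-2,6,6-trimethyl-4-(triethylsilyloxy)cyclohex-1-en-1-yl]nona-2,4,6-trien-8-ynal
Conditions: MnO2, CH2Cl2, rt, dark
Reagents that add atoms: none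
Why: Manganese dioxide oxidation of the polyenyl allylic alcohol gives the polyenal under neutral conditions.

Step 22
Reactants: 30 (2E,4E,6E)-7-methyl-9-[(4R)-2,6,6-trimethyl-4-(triethylsilyloxy)cyclohex-1-en-1-yl]nona-2,4,6-trien-8-ynal
Product: 31 (2E,4E,6E,8E)-2,9-dimethyl-11-[(4R)-2,6,6-trimethyl-4-(triethylsilyloxy)cyclohex-1-en-1-yl]undeca-2,4,6,8-tetraen-10-ynal
Conditions: Ph3P=C(Me)CHO, toluene, 80 °C, dark
Reagents that add atoms: 2-(triphenylphosphoranylidene)propanal, CC(C=O)=P(c1ccccc1)(c1ccccc1)c1ccccc1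
Why: Wittig olefination with the stabilised formyl ylide should give the (E)-α-methyl enal, which is too hindered and too electron-rich to be homologated a second time.

Step 23
Reactants: 31 (2E,4E,6E,8E)-2,9-dimethyl-11-[(4R)-2,6,6-trimethyl-4-(triethylsilyloxy)cyclohex-1-en-1-yl]undeca-2,4,6,8-tetraen-10-ynal; 32 3-bromofuran-2(5H)-one
Product: 35 (5Z)-3-bromo-5-[(2E,4E,6E,8E)-2,9-dimethyl-11-[(4R)-2,6,6-trimethyl-4-(triethylsilyloxy)cyclohex-1-en-1-yl]undeca-2,4,6,8-tetraen-10-yn-1-ylidene]furan-2(5H)-one, via silyloxyfuran 33 (not isolated), via aldol silyl ether 34 (not isolated)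
Conditions: TBSOTf, i-Pr2NEt, CH2Cl2, −78 → 0 °C; then DBU, 0 °C → rt, dark
Reagents that add atoms: none
Why: One-pot vinylogous Mukaiyama aldol–elimination, in which the butenolide is silylated to the 2-silyloxyfuran, this adds through C5 to the silyl-triflate-activated aldehyde carbon, and DBU then expels silanol (E1cB) to give the thermodynamically preferred (Z)-γ-ylidenebutenolide.

Step 24
Reactants: 20 (1R,4S,6R)-1-[(E)-2-(tributylstannyl)ethenyl]-2,2,6-trimethyl-4,6-bis(triethylsilyloxy)cyclohexan-1-ol; 35 (5Z)-3-bromo-5-[(2E,4E,6E,8E)-2,9-dimethyl-11-[(4R)-2,6,6-trimethyl-4-(triethylsilyloxy)cyclohex-1-en-1-yl]undeca-2,4,6,8-tetraen-10-yn-1-ylidene]furan-2(5H)-one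
Product: 36 (5Z)-3-[(E)-2-[(1R,4S,6R)-1-hydroxy-2,2,6-trimethyl-4,6-bis(triethylsilyloxy)cyclohexyl]ethenyl]-5-[(2E,4E,6E,8E)-2,9-dimethyl-11-[(4R)-2,6,6-trimethyl-4-(triethylsilyloxy)cyclohex-1-en-1-yl]undeca-2,4,6,8-tetraen-10-yn-1-ylidene]furan-2(5H)-one
Conditions: Pd2(dba)3 (5 mol %), AsPh3 (40 mol %), NMP, rt → 40 °C, dark
Reagents that add atoms: none
Why: Stille coupling of the (E)-alkenylstannane with the α-bromobutenolide forms the bond between the vinyl link and the lactone with retention of both alkene geometries, under neutral conditions that tolerate the free tertiary alcohol and the polyene.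

Step 25
Reactants: 36 (5Z)-3-[(E)-2-[(1R,4S,6R)-1-hydroxy-2,2,6-trimethyl-4,6-bis(triethylsilyloxy)cyclohexyl]ethenyl]-5-[(2E,4E,6E,8E)-2,9-dimethyl-11-[(4R)-2,6,6-trimethyl-4-(triethylsilyloxy)cyclohex-1-en-1-yl]undeca-2,4,6,8-tetraen-10-yn-1-ylidene]furan-2(5H)-one
Product: 37 (5Z)-3-[(E)-2-[(1R,2R,4S)-1,2,4-trihydroxy-2,6,6-trimethylcyclohexyl]ethenyl]-5-[(2E,4E,6E,8E)-11-[(4R)-4-hydroxy-2,6,6-trimethylcyclohex-1-en-1-yl]-2,9-dimethylundeca-2,4,6,8-tetraen-10-yn-1-ylidene]furan-2(5H)-one (CNP0163979.1)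
Conditions: HF·pyridine, pyridine, THF, 0 °C → rt, dark
Reagents that add atoms: none
Why: Fluoride-mediated cleavage of the three triethylsilyl ethers under pyridine-buffered conditions should leave the ylidenebutenolide, the polyene and the tertiary allylic alcohol untouched, and no stereocentre is affected.

Compound list
1 | mesityl oxide (4-methylpent-3-en-2-one) | CC(C)=CC(C)=O | starting material
2 | lithium 4-methylpenta-1,3-dien-2-olate | [Li]OC(=C)C=C(C)C | intermediate (not isolated)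
3 | 4-methyl-2-(trimethylsilyloxy)penta-1,3-diene | C=C(O[Si](C)(C)C)C=C(C)C | intermediate
4 | methyl pyruvate | CC(=O)C(=O)OC | starting material
5 | methyl (2R)-2,6-dimethyl-4-oxo-2-(trimethylsilyloxy)hept-5-enoate | CC(C)=CC(=O)C[C@@](C(=O)OC)(C)O[Si](C)(C)C | intermediate (not isolated)
6 | methyl (2R)-2-hydroxy-2,6-dimethyl-4-oxohept-5-enoate | CC(C)=CC(=O)C[C@@](C(=O)OC)(C)O | intermediate
7 | methyl (2R)-2,6-dimethyl-4-oxo-2-(triethylsilyloxy)hept-5-enoate | CC(C)=CC(=O)C[C@@](C(=O)OC)(C)O[Si](CC)(CC)CC | intermediate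
8 | methyl (2R,4R)-4-hydroxy-2,6-dimethyl-2-(triethylsilyloxy)hept-5-enoate | CC(C)=C[C@H](O)C[C@@](C(=O)OC)(C)O[Si](CC)(CC)CC | intermediate
9 | methyl (2R,4R)-2,6-dimethyl-2,4-bis(triethylsilyloxy)hept-5-enoate | CC(C)=C[C@H](O[Si](CC)(CC)CC)C[C@@](C(=O)OC)(C)O[Si](CC)(CC)CC | intermediate
10 | (2R,4R)-2,6-dimethyl-2,4-bis(triethylsilyloxy)hept-5-enal | CC(C)=C[C@H](O[Si](CC)(CC)CC)C[C@@](C=O)(C)O[Si](CC)(CC)CC | intermediate
11 | benzyl chloromethyl ether | ClCOCc1ccccc1 | starting material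
12 | [(benzyloxy)methyl]tributylstannane | CCCC[Sn](CCCC)(CCCC)COCc1ccccc1 | intermediate
13 | (benzyloxy)methyllithium | [Li]COCc1ccccc1 | intermediate (not isolated)
14 | (3R,5R)-1-(benzyloxy)-3,7-dimethyl-3,5-bis(triethylsilyloxy)oct-6-en-2-ol (both C2 epimers) | CC(C)=C[C@H](O[Si](CC)(CC)CC)C[C@@](C(O)COCc1ccccc1)(C)O[Si](CC)(CC)CC | intermediate
15 | (3R,5R)-1-(benzyloxy)-3,7-dimethyl-3,5-bis(triethylsilyloxy)oct-6-en-2-one | CC(C)=C[C@H](O[Si](CC)(CC)CC)C[C@@](C(=O)COCc1ccccc1)(C)O[Si](CC)(CC)CC | intermediate (key-step precursor)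
16 | (1S,4S,6R)-1-[(benzyloxy)methyl]-2,2,6-trimethyl-4,6-bis(triethylsilyloxy)cyclohexan-1-ol | c1ccccc1COC[C@@]2(O)C(C)(C)C[C@H](O[Si](CC)(CC)CC)C[C@@]2(C)O[Si](CC)(CC)CC | intermediate (key-step product)
17 | (1S,4S,6R)-1-(hydroxymethyl)-2,2,6-trimethyl-4,6-bis(triethylsilyloxy)cyclohexan-1-ol | OC[C@@]1(O)C(C)(C)C[C@H](O[Si](CC)(CC)CC)C[C@@]1(C)O[Si](CC)(CC)CC | intermediate
18 | (1R,4S,6R)-1-hydroxy-2,2,6-trimethyl-4,6-bis(triethylsilyloxy)cyclohexane-1-carbaldehyde | O=C[C@@]1(O)C(C)(C)C[C@H](O[Si](CC)(CC)CC)C[C@@]1(C)O[Si](CC)(CC)CC | intermediate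
19 | (1S,4S,6R)-1-ethynyl-2,2,6-trimethyl-4,6-bis(triethylsilyloxy)cyclohexan-1-ol | C#C[C@@]1(O)C(C)(C)C[C@H](O[Si](CC)(CC)CC)C[C@@]1(C)O[Si](CC)(CC)CC | intermediate
20 | (1R,4S,6R)-1-[(E)-2-(tributylstannyl)ethenyl]-2,2,6-trimethyl-4,6-bis(triethylsilyloxy)cyclohexan-1-ol | CCCC[Sn](CCCC)(CCCC)/C=C/[C@@]1(O)C(C)(C)C[C@H](O[Si](CC)(CC)CC)C[C@@]1(C)O[Si](CC)(CC)CC | intermediate
21 | (4R,6R)-actinol ((4R,6R)-4-hydroxy-2,2,6-trimethylcyclohexan-1-one) | O=C1C(C)(C)C[C@H](O)C[C@H]1C | starting material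
22 | (4R,6R)-2,2,6-trimethyl-4-(triethylsilyloxy)cyclohexan-1-one | O=C1C(C)(C)C[C@H](O[Si](CC)(CC)CC)C[C@H]1C | intermediate
23 | lithium (4R)-2,6,6-trimethyl-4-(triethylsilyloxy)cyclohex-1-en-1-olate | CC1=C(O[Li])C(C)(C)C[C@H](O[Si](CC)(CC)CC)C1 | intermediate (not isolated)
24 | (4R)-2,6,6-trimethyl-4-(triethylsilyloxy)cyclohex-1-en-1-yl trifluoromethanesulfonate | CC1=C(OS(=O)(=O)C(F)(F)F)C(C)(C)C[C@H](O[Si](CC)(CC)CC)C1 | intermediate
25 | (2E)-3-methylpent-2-en-4-yn-1-ol | C#C/C(C)=C/CO | starting material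
26 | (2E)-3-methyl-5-[(4R)-2,6,6-trimethyl-4-(triethylsilyloxy)cyclohex-1-en-1-yl]pent-2-en-4-yn-1-ol | CC1=C(C#C/C(C)=C/CO)C(C)(C)C[C@H](O[Si](CC)(CC)CC)C1 | intermediate
27 | (2E)-3-methyl-5-[(4R)-2,6,6-trimethyl-4-(triethylsilyloxy)cyclohex-1-en-1-yl]pent-2-en-4-ynal | CC1=C(C#C/C(C)=C/C=O)C(C)(C)C[C@H](O[Si](CC)(CC)CC)C1 | intermediate
28 | ethyl (2E,4E,6E)-7-methyl-9-[(4R)-2,6,6-trimethyl-4-(triethylsilyloxy)cyclohex-1-en-1-yl]nona-2,4,6-trien-8-ynoate | CC1=C(C#C/C(C)=C/C=C/C=C/C(=O)OCC)C(C)(C)C[C@H](O[Si](CC)(CC)CC)C1 | intermediate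
29 | (2E,4E,6E)-7-methyl-9-[(4R)-2,6,6-trimethyl-4-(triethylsilyloxy)cyclohex-1-en-1-yl]nona-2,4,6-trien-8-yn-1-ol | CC1=C(C#C/C(C)=C/C=C/C=C/CO)C(C)(C)C[C@H](O[Si](CC)(CC)CC)C1 | intermediate
30 | (2E,4E,6E)-7-methyl-9-[(4R)-2,6,6-trimethyl-4-(triethylsilyloxy)cyclohex-1-en-1-yl]nona-2,4,6-trien-8-ynal | CC1=C(C#C/C(C)=C/C=C/C=C/C=O)C(C)(C)C[C@H](O[Si](CC)(CC)CC)C1 | intermediate
31 | (2E,4E,6E,8E)-2,9-dimethyl-11-[(4R)-2,6,6-trimethyl-4-(triethylsilyloxy)cyclohex-1-en-1-yl]undeca-2,4,6,8-tetraen-10-ynal | CC1=C(C#C/C(C)=C/C=C/C=C/C=C(C)/C=O)C(C)(C)C[C@H](O[Si](CC)(CC)CC)C1 | intermediate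
32 | 3-bromofuran-2(5H)-one | O=C1OCC=C1Br | starting material
33 | [(3-bromofuran-2-yl)oxy](tert-butyl)dimethylsilane | CC(C)(C)[Si](C)(C)Oc1occc1Br | intermediate (not isolated)
34 | 3-bromo-5-[(2E,4E,6E,8E)-1-(tert-butyldimethylsilyloxy)-2,9-dimethyl-11-[(4R)-2,6,6-trimethyl-4-(triethylsilyloxy)cyclohex-1-en-1-yl]undeca-2,4,6,8-tetraen-10-yn-1-yl]furan-2(5H)-one (diastereomer mixture at the two new centres) | CC1=C(C#C/C(C)=C/C=C/C=C/C=C(C)/C(O[Si](C)(C)C(C)(C)C)C2OC(=O)C(Br)=C2)C(C)(C)C[C@H](O[Si](CC)(CC)CC)C1 | intermediate (not isolated)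
35 | (5Z)-3-bromo-5-[(2E,4E,6E,8E)-2,9-dimethyl-11-[(4R)-2,6,6-trimethyl-4-(triethylsilyloxy)cyclohex-1-en-1-yl]undeca-2,4,6,8-tetraen-10-yn-1-ylidene]furan-2(5H)-one | CC1=C(C#C/C(C)=C/C=C/C=C/C=C(C)/C=C2C=C(Br)C(=O)O/2)C(C)(C)C[C@H](O[Si](CC)(CC)CC)C1 | intermediate
36 | (5Z)-3-[(E)-2-[(1R,4S,6R)-1-hydroxy-2,2,6-trimethyl-4,6-bis(triethylsilyloxy)cyclohexyl]ethenyl]-5-[(2E,4E,6E,8E)-2,9-dimethyl-11-[(4R)-2,6,6-trimethyl-4-(triethylsilyloxy)cyclohex-1-en-1-yl]undeca-2,4,6,8-tetraen-10-yn-1-ylidene]furan-2(5H)-one | CC1=C(C#C/C(C)=C/C=C/C=C/C=C(C)/C=C2C=C(/C=C/[C@@]3(O)C(C)(C)C[C@H](O[Si](CC)(CC)CC)C[C@@]3(C)O[Si](CC)(CC)CC)C(=O)O/2)C(C)(C)C[C@H](O[Si](CC)(CC)CC)C1 | intermediate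
37 | CNP0163979.1, (5Z)-3-[(E)-2-[(1R,2R,4S)-1,2,4-trihydroxy-2,6,6-trimethylcyclohexyl]ethenyl]-5-[(2E,4E,6E,8E)-11-[(4R)-4-hydroxy-2,6,6-trimethylcyclohex-1-en-1-yl]-2,9-dimethylundeca-2,4,6,8-tetraen-10-yn-1-ylidene]furan-2(5H)-one | CC1=C(C#C/C(C)=C/C=C/C=C/C=C(C)/C=C2C=C(/C=C/[C@@]3(O)C(C)(C)C[C@H](O)C[C@@]3(C)O)C(=O)O/2)C(C)(C)C[C@H](O)C1 | target

Total step count: 25.
Longest linear sequence: 15 steps (steps 1–6, 8–14, 24 and 25, from mesityl oxide).

Steps most likely to fail

Step 10. The tertiary radical may be reduced to the isobutyl group before it cyclises, the alkoxy radical may fragment so that the addition reverses, or the closure may show poor facial selectivity at C6. The fallback takes the ring from actinol instead of closing it; it sets out from enol triflate 24 and comes back at 16. Palladium-catalysed methoxycarbonylation of 24 (Pd(OAc)2, dppp, CO, MeOH, Et3N, DMF) should give methyl (4R)-2,6,6-trimethyl-4-(triethylsilyloxy)cyclohex-1-ene-1-carboxylate F1, and DIBAL-H reduction the allylic alcohol [(4R)-2,6,6-trimethyl-4-(triethylsilyloxy)cyclohex-1-en-1-yl]methanol F2. Reagent-controlled Sharpless epoxidation (Ti(OiPr)4, TBHP, the tartrate antipode that delivers oxygen to the face of the silyloxy group, expected to be L-(+)-DET) should give the syn-epoxy alcohol [(1S,4S,6S)-2,2,6-trimethyl-4-(triethylsilyloxy)-7-oxabicyclo[4.1.0]heptan-1-yl]methanol F3, which is benzylated (NaH, BnBr) to (1S,4S,6S)-1-[(benzyloxy)methyl]-2,2,6-trimethyl-4-(triethylsilyloxy)-7-oxabicyclo[4.1.0]heptane F4. Acid-catalysed hydrolysis (aqueous HClO4, THF) should open the epoxide at the methyl-bearing carbon with inversion (trans-diaxial opening) and remove the silyl group, giving (1S,2R,4S)-1-[(benzyloxy)methyl]-2,6,6-trimethylcyclohexane-1,2,4-triol F5. Silylation of the secondary and the less hindered tertiary hydroxyl (TESCl/imidazole, then TESOTf/2,6-lutidine at low temperature) returns to 16.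

Step 23. The silyloxyfuran may attack the activated polyenal in a conjugate sense, the polyenyl silyl ether may ionise and decompose under the Lewis acid, or the elimination may give a poor Z/E ratio. The fallback builds the ylidene lactone by alkyne coupling and lactonisation instead of aldol condensation; it sets out from enynal 27 and enynol 25 and comes back at 35. Wittig homologation of 27 with (triphenylphosphoranylidene)acetaldehyde should give (2E,4E)-5-methyl-7-[(4R)-2,6,6-trimethyl-4-(triethylsilyloxy)cyclohex-1-en-1-yl]hepta-2,4-dien-6-ynal F6, and 25 with PPh3·HBr should give [(2E)-3-methylpent-2-en-4-yn-1-yl]triphenylphosphonium bromide F7. Wittig reaction of F7 with F6 (NaOMe, CH2Cl2/MeOH), followed by iodine-catalysed equilibration to the all-E isomer, should give the terminal polyenyne triethyl({(1R)-4-[(3E,5E,7E,9E)-3,10-dimethyldodeca-3,5,7,9-tetraene-1,11-diyn-1-yl]-3,5,5-trimethylcyclohex-3-en-1-yl}oxy)silane F8. Bromine addition to propiolic acid gives (2E)-2,3-dibromoprop-2-enoic acid F9; Sonogashira coupling of F8 at the β-bromide of F9 with 5-exo-dig lactonisation in the same flask (Pd(PPh3)4, CuI, Et3N, MeCN; AgNO3 if the cyclisation lags) should give 35 with the Z geometry fixed by anti addition across the alkyne.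

Step 4. Facial selectivity may be poor, because the neopentyl-type CH2 arm can compete with the isobutenyl group as the large substituent and the existing C2 centre may be mismatched with the catalyst. The fallback replaces catalyst control by separation and inversion; it sets out from 7 and comes back at 8. Luche reduction of 7 (NaBH4, CeCl3, MeOH, −78 °C) gives 8 together with its C4 epimer methyl (2R,4S)-4-hydroxy-2,6-dimethyl-2-(triethylsilyloxy)hept-5-enoate F10. After chromatographic separation, F10 is inverted by Mitsunobu esterification (4-nitrobenzoic acid, PPh3, DIAD) to methyl (2R,4R)-2,6-dimethyl-4-[(4-nitrobenzoyl)oxy]-2-(triethylsilyloxy)hept-5-enoate F11, whose methanolysis (K2CO3, MeOH) returns to 8.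

Further compounds
F1 | step 10 | methyl (4R)-2,6,6-trimethyl-4-(triethylsilyloxy)cyclohex-1-ene-1-carboxylate | CC1=C(C(=O)OC)C(C)(C)C[C@H](O[Si](CC)(CC)CC)C1
F2 | step 10 | [(4R)-2,6,6-trimethyl-4-(triethylsilyloxy)cyclohex-1-en-1-yl]methanol | CC1=C(CO)C(C)(C)C[C@H](O[Si](CC)(CC)CC)C1
F3 | step 10 | [(1S,4S,6S)-2,2,6-trimethyl-4-(triethylsilyloxy)-7-oxabicyclo[4.1.0]heptan-1-yl]methanol | OC[C@@]1(O2)C(C)(C)C[C@H](O[Si](CC)(CC)CC)C[C@@]12C
F4 | step 10 | (1S,4S,6S)-1-[(benzyloxy)methyl]-2,2,6-trimethyl-4-(triethylsilyloxy)-7-oxabicyclo[4.1.0]heptane | c1ccccc1COC[C@@]1(O2)C(C)(C)C[C@H](O[Si](CC)(CC)CC)C[C@@]12C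
F5 | step 10 | (1S,2R,4S)-1-[(benzyloxy)methyl]-2,6,6-trimethylcyclohexane-1,2,4-triol | c1ccccc1COC[C@@]1(O)C(C)(C)C[C@H](O)C[C@@]1(C)O
F6 | step 23 | (2E,4E)-5-methyl-7-[(4R)-2,6,6-trimethyl-4-(triethylsilyloxy)cyclohex-1-en-1-yl]hepta-2,4-dien-6-ynal | CC1=C(C#C/C(C)=C/C=C/C=O)C(C)(C)C[C@H](O[Si](CC)(CC)CC)C1
F7 | step 23 | [(2E)-3-methylpent-2-en-4-yn-1-yl]triphenylphosphonium bromide | C#C/C(C)=C/C[P+](c1ccccc1)(c1ccccc1)c1ccccc1.[Br-]
F8 | step 23 | triethyl({(1R)-4-[(3E,5E,7E,9E)-3,10-dimethyldodeca-3,5,7,9-tetraene-1,11-diyn-1-yl]-3,5,5-trimethylcyclohex-3-en-1-yl}oxy)silane | CC1=C(C#C/C(C)=C/C=C/C=C/C=C(C)/C#C)C(C)(C)C[C@H](O[Si](CC)(CC)CC)C1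
F9 | step 23 | (2E)-2,3-dibromoprop-2-enoic acid | OC(=O)/C(Br)=C\Br
F10 | step 4 | methyl (2R,4S)-4-hydroxy-2,6-dimethyl-2-(triethylsilyloxy)hept-5-enoate | CC(C)=C[C@@H](O)C[C@@](C(=O)OC)(C)O[Si](CC)(CC)CC
F11 | step 4 | methyl (2R,4R)-2,6-dimethyl-4-[(4-nitrobenzoyl)oxy]-2-(triethylsilyloxy)hept-5-enoate | CC(C)=C[C@H](OC(=O)c1ccc(cc1)[N+](=O)[O-])C[C@@](C(=O)OC)(C)O[Si](CC)(CC)CC
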